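The rate constants are invented; the run is a simulation.

The ratio I follow is J made per Q made, and X sets it, since each Q frees two X and free X goes either to J with Z or to D.

    X → D (k1 = 6.9 h⁻¹)
    X + Z ⇌ X.Z, settled at all times (K2 = 38 L mol⁻¹)
    E + L ⇌ X + Q (K3 = 1.0, k3 = 28 L mol⁻¹ h⁻¹)
    Z + L ⇌ X + E (K4 = 0.36, k4 = 9.8 L mol⁻¹ h⁻¹)
    X + Z → J (k5 = 18 L mol⁻¹ h⁻¹)

| setting | west | east | south-west | south |
|---|---|---|---|---|
| Z | 0.076 M | 0.076 M | 0.076 M | 0.076 M |
| L | 1.20 equiv | 1.20 equiv | 1.20 equiv | 1.20 equiv (fed, over 1.25 h) |
| X | 0.500 equiv | 0.500 equiv | 0.500 equiv | 0.500 equiv |
| time | 2.5 h |  |  | 2.5 h |
| remark | everything together in a closed stirred flask, run for 2.5 h | a single well-mixed tank run continuously and read at steady state, 2.5 h in it on average | a single well-mixed tank run continuously and read at steady state, 25.0 h in it on average | a stirred flask in which L is dosed at a steady rate over 1.25 h without added volume, worked up at 2.5 h |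

- the set-up with the highest share of Q in all that became Q or J, at the outlet or at the end ("none" if the first two lie within 2 percentage points) (west / east / south-west / south / none)
- share of Q in all that became Q or J, at the outlet or at the end, west
- share of Q in all that became Q or J, at the outlet or at the end, east
- share of Q in all that became Q or J, at the outlet or at the end, south-west
- share of Q in all that became Q or J, at the outlet or at the end, south

- X is meant together with its X.Z
- the stated concentrations are those of everything mixed, before any reaction; amounts are the same in each set-up
- the feed brings no volume worth counting
- run time (west): 2.5 h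

While free Z holds still, both losses of free X are pseudo-first-order, so X falls exponentially. Integrating the J rate over that fall gives the X supplied times J's rate over the sum of J's and D's rates: the branching ratio 16.5%, here for Z as charged. Binding into X.Z also takes Z: with X as charged, free Z starts near 0.0509 M, which gives a ratio of 11.7%, lower than the 16.5% for Z as charged. I carry 16.5% for the charged X as the high end. For the tank rows I assume L stands at 0.0456 M in the east tank, 0.5 of its charge. I let it fall with time in the tank to 0.00829 M in the south-west tank. I also assume Q reaches 0.5 of the Z charged everywhere. The ratio depends on the Z that X meets: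

- Z as charged, 0.076 M: 16.5%
- Z at 0.0380 M, my guess for west once X is being freed: 9.02%
- Z at 0.0570 M, my guess for south once X is being freed: 12.9%
- east tank, Z 0.0359 M: 8.56%
- south-west tank, Z 0.0251 M: 6.14%

Reading the first row: with Z as charged, X halves in 0.326 h. That is sooner than Z halves by its exchange with L as charged, 0.776 h, and sooner than the dose ends. So in west I let the charged X take this row and the freed X the second, which gives 74.3%. In south L comes in over 1.25 h, so I let the charged X take this row and the freed X the third, which gives 70.2%.

In a tank, charged and freed X alike enter standing Z, so one row serves: 79.6% for east and 84.4% for south-west. My choice is south-west.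

The forecast also picks south-west, with 75% west, 77% east, 85% south-west and 66% south, lower than mine for south, since “J gets a head start and the fed flask comes out worst”.

The simulation gives south-west as best at 84.5%, then 76.4% east, 75.3% west and 71.8% south, 5.8 percentage points above the forecast for south. The south-west tank reads Z at 0.0231 M, which makes the ratio 5.68%. With L read at 0.00876 M, X charged and freed comes to 1.58 per Z charged. With Q at 48.5%, that gives a share of 84.4%. Striking out the loss to D in the east tank sets the ratio to 1, two J per Q, a share of 33.3%; that run stands at 32.8%.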